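**Retrosynthetic overview**
- Target ⇒ its bis-benzyl (ester + aryl ether) derivative by final hydrogenolysis ⇒ the (R)-secondary alcohol by acetylation.
- Key disconnection ArCH2–CH(O): a benzylic pinacol boronate plus (S)-α-lithiated dodecyl 2,4,6-triisopropylbenzoate (TIB ester), a sparteine-derived chiral hydroxyalkyl-anion (d1) equivalent. A stereospecific 1,2-boronate shift makes the C–C bond and the stereocentre together; oxidation gives the alcohol.
- Benzylic boronate ⇐ lateral lithiation/borylation of benzyl 4-(benzyloxy)-2-methoxy-6-methylbenzoate ⇐ orsellinic acid (one-pot bis-benzylation/O-methylation); TIB ester ⇐ 1-dodecanol.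
- No ring is formed: the only ring, the benzene ring, is bought as orsellinic acid.

Assumption: the stereocentre in the given SMILES is (R); orsellinic acid, 1-dodecanol, 2,4,6-triisopropylbenzoic acid and (−)-sparteine are bought.

**Step 1**
Reactants: 1 orsellinic acid (2,4-dihydroxy-6-methylbenzoic acid)
Product: 3 benzyl 4-(benzyloxy)-2-methoxy-6-methylbenzoate, via benzyl 4-(benzyloxy)-2-hydroxy-6-methylbenzoate 2 (not isolated)
Conditions: BnBr (2.05 equiv), K2CO3, DMF, 0 °C to rt; then MeI, 50 °C
Reagents that add atoms: benzyl bromide BrCc1ccccc1; iodomethane CI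
Why: One-pot Williamson O-alkylation: the carboxylate and the free para-hydroxyl are benzylated first because the ortho-hydroxyl is hydrogen-bonded to the carbonyl, and this chelated phenol is then methylated by excess MeI on warming.

**Step 2**
Reactants: 3 benzyl 4-(benzyloxy)-2-methoxy-6-methylbenzoate
Product: 5 benzyl 4-(benzyloxy)-2-methoxy-6-[(4,4,5,5-tetramethyl-1,3,2-dioxaborolan-2-yl)methyl]benzoate, via lateral benzyllithium 4 (not isolated)
Conditions: LiN(iPr)2, THF, −78 °C; iPrOBpin, −78 to −20 °C; AcOH, −78 °C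
Reagents that add atoms: 2-isopropoxy-4,4,5,5-tetramethyl-1,3,2-dioxaborolane CC(C)OB1OC(C)(C)C(C)(C)O1
Why: Proposed new method: lateral (benzylic) lithiation of the o-toluate by LiN(iPr)2 is standard and gives an extended dienolate whose trapping by the borate is expected at carbon because only C-borylation restores the aromatic ring, the closest known reaction types being borate trapping of laterally lithiated o-toluamides and C-silylation of toluate anions.

**Step 3**
Reactants: 6 1-dodecanol
Product: 7 dodecyl 2,4,6-triisopropylbenzoate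
Conditions: 2,4,6-triisopropylbenzoic acid, PPh3, DIAD, THF, 0 °C to rt
Reagents that add atoms: 2,4,6-triisopropylbenzoic acid CC(C)c1cc(C(C)C)c(C(=O)O)c(C(C)C)c1
Why: Mitsunobu esterification of a primary alcohol with the hindered acid installs the directing/leaving group needed for α-lithiation; no stereocentre is involved.

**Step 4**
Reactants: 7 dodecyl 2,4,6-triisopropylbenzoate; 5 benzyl 4-(benzyloxy)-2-methoxy-6-[(4,4,5,5-tetramethyl-1,3,2-dioxaborolan-2-yl)methyl]benzoate
Product: 11 benzyl 4-(benzyloxy)-2-[(2R)-2-hydroxytridecyl]-6-methoxybenzoate, via (S)-1-lithiododecyl 2,4,6-triisopropylbenzoate 8 (not isolated), via lithium boronate complex 9 (not isolated), via (R)-secondary pinacol boronic ester 10 (not isolated)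
Conditions: 7 (1.4 equiv), s-BuLi (1.3 equiv), (−)-sparteine, Et2O, −78 °C, 5 h; 5 (1.0 equiv), −78 °C then reflux; then 30% H2O2, aq NaHCO3, THF, 0 °C to rt
Reagents that add atoms: hydrogen peroxide OO
Why: Hoppe–Aggarwal lithiation–borylation: (−)-sparteine-directed removal of the pro-S proton gives the configurationally stable α-oxyalkyllithium 8 (an umpoled hydroxyalkyl anion), which adds to boron with retention, the benzyl group then shifts from boron to carbon with inversion and loss of the TIB carboxylate (C–C bond and stereocentre formed together), and buffered peroxide oxidation with retention gives the (R)-alcohol while keeping alkoxide concentration too low for lactonisation onto the hindered benzyl ester.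

**Step 5**
Reactants: 11 benzyl 4-(benzyloxy)-2-[(2R)-2-hydroxytridecyl]-6-methoxybenzoate
Product: 12 benzyl 2-[(2R)-2-acetoxytridecyl]-4-(benzyloxy)-6-methoxybenzoate
Conditions: Ac2O, pyridine, DMAP (cat.), CH2Cl2, 0 °C
Reagents that add atoms: acetic anhydride CC(=O)OC(C)=O
Why: DMAP-catalysed O-acetylation of the secondary alcohol is faster than lactonisation and breaks no bond at the stereocentre, so the (R) configuration is kept.

**Step 6**
Reactants: 12 benzyl 2-[(2R)-2-acetoxytridecyl]-4-(benzyloxy)-6-methoxybenzoate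
Product: 13 2-[(2R)-2-acetoxytridecyl]-4-hydroxy-6-methoxybenzoic acid
Conditions: H2 (1 atm), 10% Pd/C, EtOAc, rt
Reagents that add atoms: none
Why: Catalytic hydrogenolysis cleaves both O-benzyl groups (ester and aryl ether) as toluene under neutral conditions, leaving the non-benzylic secondary acetate and the stereocentre untouched.

**Compound list**
1 | orsellinic acid (2,4-dihydroxy-6-methylbenzoic acid) | Cc1cc(O)cc(O)c1C(=O)O | starting material
2 | benzyl 4-(benzyloxy)-2-hydroxy-6-methylbenzoate | Cc1cc(OCc2ccccc2)cc(O)c1C(=O)OCc1ccccc1 | intermediate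
3 | benzyl 4-(benzyloxy)-2-methoxy-6-methylbenzoate | Cc1cc(OCc2ccccc2)cc(OC)c1C(=O)OCc1ccccc1 | intermediate
4 | benzyl 4-(benzyloxy)-2-(lithiomethyl)-6-methoxybenzoate (lateral benzyllithium, drawn C-bound; in solution an extended lithium dienolate) | [Li]Cc1cc(OCc2ccccc2)cc(OC)c1C(=O)OCc1ccccc1 | intermediate
5 | benzyl 4-(benzyloxy)-2-methoxy-6-[(4,4,5,5-tetramethyl-1,3,2-dioxaborolan-2-yl)methyl]benzoate | CC1(C)OB(Cc2cc(OCc3ccccc3)cc(OC)c2C(=O)OCc2ccccc2)OC1(C)C | intermediate
6 | 1-dodecanol | CCCCCCCCCCCCO | starting material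
7 | dodecyl 2,4,6-triisopropylbenzoate | CCCCCCCCCCCCOC(=O)c1c(C(C)C)cc(C(C)C)cc1C(C)C | intermediate
8 | (S)-1-lithiododecyl 2,4,6-triisopropylbenzoate (as its (−)-sparteine complex) | CCCCCCCCCCC[C@H]([Li])OC(=O)c1c(C(C)C)cc(C(C)C)cc1C(C)C | intermediate
9 | lithium [2-(benzyloxycarbonyl)-5-(benzyloxy)-3-methoxybenzyl][(1S)-1-(2,4,6-triisopropylbenzoyloxy)dodecyl](pinacolato)borate | [Li+].CCCCCCCCCCC[C@H]([B-]1(Cc2cc(OCc3ccccc3)cc(OC)c2C(=O)OCc2ccccc2)OC(C)(C)C(C)(C)O1)OC(=O)c1c(C(C)C)cc(C(C)C)cc1C(C)C | intermediate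
10 | benzyl 4-(benzyloxy)-2-methoxy-6-[(2R)-2-(4,4,5,5-tetramethyl-1,3,2-dioxaborolan-2-yl)tridecyl]benzoate | CCCCCCCCCCC[C@H](Cc1cc(OCc2ccccc2)cc(OC)c1C(=O)OCc1ccccc1)B1OC(C)(C)C(C)(C)O1 | intermediate
11 | benzyl 4-(benzyloxy)-2-[(2R)-2-hydroxytridecyl]-6-methoxybenzoate | CCCCCCCCCCC[C@H](Cc1cc(OCc2ccccc2)cc(OC)c1C(=O)OCc1ccccc1)O | intermediate
12 | benzyl 2-[(2R)-2-acetoxytridecyl]-4-(benzyloxy)-6-methoxybenzoate | CCCCCCCCCCC[C@H](Cc1cc(OCc2ccccc2)cc(OC)c1C(=O)OCc1ccccc1)OC(C)=O | intermediate
13 | 2-[(2R)-2-acetoxytridecyl]-4-hydroxy-6-methoxybenzoic acid | CCCCCCCCCCC[C@H](Cc1cc(O)cc(OC)c1C(=O)O)OC(C)=O | target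

**Totals**
Total step count: 6. Longest linear sequence: 5 steps (steps 1, 2, 4, 5, 6); step 3 is a one-step side branch.

**Three steps most likely to fail**

Step 4 (key lithiation–borylation). The risks are:
- proton transfer from the acidic benzylic CH2 of 5 to the lithiated species 8;
- attack of 8 on the benzyl ester instead of boron;
- lactonisation of 11 to the dihydroisocoumarin during oxidation or work-up. The buffered oxidation and prompt acetylation in step 5 are there to limit this.

Expected er is about 96:4 to 98:2, set by sparteine. The fallback sets out from 3 and 6 and comes back at 10. It moves the boron to the other partner, so the acidic benzylboronate 5 never meets a strong base. Compound 6 is carbamoylated (N,N-diisopropylcarbamoyl chloride, Et3N, toluene, reflux) to dodecyl N,N-diisopropylcarbamate F1. Treatment with s-BuLi and (−)-sparteine in Et2O at −78 °C gives (S)-1-lithiododecyl N,N-diisopropylcarbamate F2, which is trapped with iPrOBpin as the isolable (S)-1-(4,4,5,5-tetramethyl-1,3,2-dioxaborolan-2-yl)dodecyl N,N-diisopropylcarbamate F3. The lateral benzyllithium 4 (from 3 and LiN(iPr)2, THF, −78 °C) is then added to F3 to give the lithium boronate complex F4. With MgBr2·OEt2 at reflux, F4 undergoes the same invertive benzyl 1,2-shift with loss of the carbamate to give 10, which is oxidised to 11 as in the route.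

Step 2 (lateral lithiation–borylation). The risks are O- rather than C-borylation, self-condensation of the toluate anion, and protodeboronation of 5 on work-up. The fallback sets out from 3 and comes back at 5. The C–B bond is made by cross-coupling instead of anion trapping. The anion 4 is added inversely to C2Cl6 in THF at −78 °C to give benzyl 4-(benzyloxy)-2-(chloromethyl)-6-methoxybenzoate F5. Miyaura borylation of this benzylic chloride (B2pin2, Pd(dba)2, P(4-MeOC6H4)3, KOAc, toluene, 50 °C) gives 5.

Step 1 (one-pot regioselective alkylation). The risks are over-benzylation at the chelated ortho-hydroxyl and decarboxylation of 1. The fallback sets out from 1 and comes back at 2. The acid and ortho-hydroxyl are tied together first so that the regiochemistry is unambiguous. Acetone, (CF3CO)2O and CF3CO2H convert 1 into 7-hydroxy-2,2,5-trimethyl-4H-1,3-benzodioxin-4-one F6, in which only the para-hydroxyl is free. BnBr and K2CO3 in acetone give 7-(benzyloxy)-2,2,5-trimethyl-4H-1,3-benzodioxin-4-one F7. BnOH with NaH in THF opens the dioxinone, releasing acetone, to give 2, which is methylated (MeI, K2CO3, DMF) to 3.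

**Further compounds**
F1 | step 4 | dodecyl N,N-diisopropylcarbamate | CCCCCCCCCCCCOC(=O)N(C(C)C)C(C)C
F2 | step 4 | (S)-1-lithiododecyl N,N-diisopropylcarbamate | CCCCCCCCCCC[C@H]([Li])OC(=O)N(C(C)C)C(C)C
F3 | step 4 | (S)-1-(4,4,5,5-tetramethyl-1,3,2-dioxaborolan-2-yl)dodecyl N,N-diisopropylcarbamate | CCCCCCCCCCC[C@H](B1OC(C)(C)C(C)(C)O1)OC(=O)N(C(C)C)C(C)C
F4 | step 4 | lithium [2-(benzyloxycarbonyl)-5-(benzyloxy)-3-methoxybenzyl][(1S)-1-(N,N-diisopropylcarbamoyloxy)dodecyl](pinacolato)borate | [Li+].CCCCCCCCCCC[C@H]([B-]1(Cc2cc(OCc3ccccc3)cc(OC)c2C(=O)OCc2ccccc2)OC(C)(C)C(C)(C)O1)OC(=O)N(C(C)C)C(C)C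
F5 | step 2 | benzyl 4-(benzyloxy)-2-(chloromethyl)-6-methoxybenzoate | ClCc1cc(OCc2ccccc2)cc(OC)c1C(=O)OCc1ccccc1
F6 | step 1 | 7-hydroxy-2,2,5-trimethyl-4H-1,3-benzodioxin-4-one | Cc1cc(O)cc2OC(C)(C)OC(=O)c12
F7 | step 1 | 7-(benzyloxy)-2,2,5-trimethyl-4H-1,3-benzodioxin-4-one | Cc1cc(OCc3ccccc3)cc2OC(C)(C)OC(=O)c12
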